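Remark (assumption): neolignan locants are used. Ring A is the 3,4,5-trimethoxyphenyl ring with side chain C7 (acetoxy), C8, C9; ring B is the central ring (oxygen at C4', side chain C7', C8', C9'); ring C is the propenyl-bearing ring (ether oxygen at C4''). The target is read from its SMILES as (7S,8R,8'R) with an E propenyl group.

Remark (structure check): the descriptors of the imide 7, the benzylic bromide 20 and the alkylated imide 22 were derived atom by atom from this reading. An (R) auxiliary, a (7S,8R) bromide and an (S) α-carbon that becomes (R)-C8' after reduction are mutually consistent.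

## Structural features

The target is an acyclic sesquineolignan whose only rings are three benzene rings: ring A (3,4,5-trimethoxyphenyl), ring B (3,5-dimethoxy, 1,4-disubstituted) and ring C (2,6-dimethoxy-4-(E)-propenylphenoxy). The rings are joined by two three-carbon chains through two alkyl aryl ether bonds, C8–O–C4' and C8'–O–C4''. C7 (S, benzylic, acetoxy) and C8 (R, aryloxy, methyl) are adjacent and erythro, whereas C8' (R) is separated from them by ring B, receives no stereochemical relay and must be set on its own. The fragile groups are the (E)-propenyl styrene (acids, hydrogenation, radicals and oxidants), the benzylic C7 acetate on an electron-rich ring (base, hydrides, ionisation), and any α-aryloxy carbonyl intermediate, which can epimerise. The real difficulty is that both ether oxygens belong to phenols flanked by two methoxy groups and both sit on secondary carbons, and C8' has no neighbouring function that could direct its formation. The key step uses the substitution pattern of C8', which carries the ring C aryloxy oxygen, the benzylic C7' of ring B and the methyl C9'. If C9' is raised to the acyl level, C8' becomes the α-carbon of an aryloxyacetic acid derivative, and its chiral enolate can be benzylated by C7', forming the C7'–C8' bond and the C8' stereocentre in one operation.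

## Logic of the disconnections

27 to 26 to 25: the O–acetyl bond at C7 is cut, and the hydroxyl of 26 is traced to the silyl ether 25. An acetate would not survive the amide base or the three hydride reagents used later, so the C7 oxygen travels as a silyl ether from 16 to 25. Nothing is simplified structurally, but the base-labile ester is confined to the last step. The forward steps must leave the propenyl group and the benzylic C7–O bond untouched.

25 to 24 to 23 to 22: the three C9'–H bonds are traced back to an acyl carbon (C9'–H to C9'–O in 24 and 23, then to the imide carbonyl of 22). This gives C8' an acidifying carbonyl and a place to attach a chiral controller. The price is three redox or activation steps, which must not touch the propenyl group, the silyl ether or the C8' configuration.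

22 to 7 + 20 (through 21): the C7'–C8' bond is cut. This is the convergent cut: it separates the ring C unit 7 from the ring A–B unit 20, two pieces of similar size, each with its own stereochemistry settled. The forward step needs a face-selective SN2 alkylation by the cold enolate 21. Because such enolates do not tolerate warming, 20 is made the limiting partner and 7 is used in excess.

7 to 4 + 5 (through 6), 4 to 2 + 3, 2 to 1: the N–acyl bond, the O–CH2 bond and the position of the double bond are cut or changed. The ring C ether is thereby formed at a primary carbon of 3, so the hindered phenol never has to attack a secondary carbon. The demand is an E-selective alkene transposition from 1 to 2, placed first so that every later intermediate already carries the final side chain.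

20 to 19 to 16 (through 17 and 18): the C7'–Br bond is traced to C7'–OH, and the C1'–C7' bond is cut back to the aryl bromide 16 and a one-carbon electrophile. The bromine on ring B is an inert placeholder through steps 4 to 8 and allows ring B to be bought as 9. The forward step needs a halogen–metal exchange that tolerates the silyl ether, and a neutral bromination.

16 to 15 to 14: the O–Si bond and the C7–H bond are cut. C7 is set by 1,2-induction from C8 in a chelated ketone, so no second chiral reagent is needed. The demand is a hydride source that reduces through a chelate, with no epimerisation at C8.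

14 to 11 + 12 (through 13), 11 to 10: the aryl–carbonyl bond C1–C7 is cut, and the amide is traced to the ester. Ring A then comes from a simple aryl bromide. The forward steps need a single addition of 13 and configurational stability of the α-aryloxy carbonyl compounds.

10 to 8 + 9: the C8–O bond is cut with inversion, taking C8 from the chiral pool. This substitution by a hindered phenol at a secondary carbon is acceptable because the carbon is activated by the ester and carries only a methyl group.

## Other disconnections considered

Alternative 1: The cut is the C7–C8 bond of the ring A side chain.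
- Forward key step: a thiamine diphosphate-dependent carboligase of the benzoylformate decarboxylase type would turn 3,4,5-trimethoxybenzaldehyde A1 into an enzyme-bound acyl-anion equivalent and add it to acetaldehyde A2. The product would be the ketol A3, (S)-2-hydroxy-1-(3,4,5-trimethoxyphenyl)propan-1-one.
- In its favour: C8 would be created catalytically from the two achiral aldehydes A1 and A2 in water, without organometallic reagents. A3 could be joined to 9 by a Mitsunobu inversion to reach 14 in two steps, against three (steps 4 to 6) here. On step count for the ring A–B half it is the better plan.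
- Against it here: the donor site must accept A1, a benzaldehyde substituted at both meta positions and at para, so rate and enantioselectivity are uncertain. The acceptor A2 can self-ligate and damage the protein. A Mitsunobu reaction at the ketol A3 is less safe than at a lactate ester, because the activated carbinol carbon lies α to an aryl ketone and can enolise, and 9 is a hindered nucleophile.
- Comparison: both plans converge on 14 and share the chelation-controlled reduction, so they are equal from there on. The lactate route starts from an enantiopure centre and only inverts it, whereas the enzymatic route must first create the centre and then invert it. The alternative does nothing for C8', so it complements the auxiliary alkylation and does not replace it.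

Alternative 2: The cut removes both hydrogens across C7'–C8'.
- Forward key step: the Z enol ether A5 would be made from the ring C aryl acetate A4 (4-bromo-2,6-dimethoxyphenyl acetate) by a Takai–Utimoto-type benzylidenation of the ester carbonyl with a silyl-protected ring B unit. A cationic catalyst of the type [Ir(C8H12)(phosphinooxazoline)][B(C6H3(CF3)2)4] would then hydrogenate one face of the trisubstituted C7'=C8' bond to give the (R)-ether A6.
- In its favour: C9' is a methyl group from the start, so steps 12 to 14 would disappear and no stoichiometric auxiliary is used. On redox and atom economy it is the better plan. The C8'–O bond is again made at an acyl carbon, so it equals the chosen plan in avoiding substitution by a hindered phenol at a secondary carbon.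
- Against it here: hydrogenation cannot coexist with the propenyl group, so ring C must carry bromine and the propenyl group must be added afterwards by cross-coupling. The stereogenic carbon bears an aryloxy group flanked by two methoxy groups, a demanding substrate for this catalyst class. The catalyst is strongly Brønsted acidic under hydrogen, and aryl enol ethers can hydrolyse. The enantioselectivity would depend on the geometric purity of A5, and benzylidenation of the aryl ester A4, with phenoxide as a ready leaving group, is itself uncertain. Ring A would be attached afterwards through the ring B phenol, which makes the sequence linear.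
- Comparison: the step count is probably equal or slightly lower. Face selection would come from a catalyst pocket that must be found by screening, against a chelated enolate whose facial bias is predictable. The alternative is better on C9' economy and worse on convergence.

Alternative 3: The cut is the aryl–oxygen bond O–C4' of ring B, not the alkyl–oxygen bond.
- Forward key step: the potassium alkoxide of A7, (1S,2R)-1-(allyloxy)-1-(3,4,5-trimethoxyphenyl)propan-2-ol, would attack C4 of 4-fluoro-3,5-dimethoxybenzaldehyde A8. The Meisenheimer adduct loses fluoride to give the aryl ether aldehyde A9. No bond to C8 is touched, so its configuration is retained. The formyl group of A9 would then be turned into the next secondary carbinol (olefination, asymmetric epoxidation with the same chiral catalyst that served for A7, regioselective benzylic C–O reduction). The SNAr would be repeated, and the last formyl group would become the propenyl group.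
- In its favour: neither ether bond is made by substitution at a stereocentre, so there are no inversion steps and no epimerisable α-aryloxy carbonyl compounds. On stereochemical safety at C8 it is better than steps 4 to 6. C7' arrives with the arene, so the formylation of step 9 is not needed. One chiral catalyst serves both halves, and neither an auxiliary nor an acyl-to-methyl reduction is required.
- Against it here: the fluorine of A8 lies between two methoxy groups and is activated only by one para formyl group, so attack by a secondary alkoxide should be slow, and the alkoxide can add to the formyl group instead. A8 is not a stock chemical. The erythro relation in A7 depends on a clean invertive opening of an electron-rich benzylic epoxide. The allyl ether must be removed in the presence of a propenyl group, and the final olefination must be E-selective.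
- Comparison: on step count and iterative economy it is the equal of the chosen plan or better. Its decisive bond formation is a deactivated, hindered SNAr, whereas the chosen plan joins a reactive benzylic bromide to a reactive enolate and is more convergent.

Key step: step 11

## Route

Step 1
Reactants: 1 4-allyl-2,6-dimethoxyphenol
Product: 2 2,6-dimethoxy-4-[(E)-prop-1-enyl]phenol
Conditions: RuHCl(CO)(PPh3)3 (1 mol %), toluene, 80 °C, argon
Reagents that add atoms: none
Why: RuHCl(CO)(PPh3)3-catalysed alkene isomerisation (hydrometalation, then β-hydride elimination) moves the double bond into conjugation with ring C; the conjugated E isomer is the thermodynamic sink, and residual Z isomer can be removed when 4 or 7 is crystallised.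

Step 2
Reactants: 2 2,6-dimethoxy-4-[(E)-prop-1-enyl]phenol; 3 bromoacetic acid
Product: 4 2-{2,6-dimethoxy-4-[(E)-prop-1-enyl]phenoxy}acetic acid
Conditions: NaH (2.3 equiv), THF, 0 °C to reflux, argon; then 1 M HCl
Reagents that add atoms: none
Why: Williamson ether synthesis; the sodium phenoxide displaces bromide at the primary carbon of sodium bromoacetate, the one electrophilic position that a di-ortho-substituted phenoxide reaches easily.

Step 3
Reactants: 4 2-{2,6-dimethoxy-4-[(E)-prop-1-enyl]phenoxy}acetic acid; 5 (R)-4-benzyl-1,3-oxazolidin-2-one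
Product: 7 (R)-4-benzyl-3-(2-{2,6-dimethoxy-4-[(E)-prop-1-enyl]phenoxy}acetyl)-1,3-oxazolidin-2-one, via mixed pivalic anhydride 6 (not isolated)
Conditions: t-BuCOCl, Et3N, THF, −20 °C to 0 °C; then LiCl, 5, rt
Reagents that add atoms: pivaloyl chloride, CC(C)(C)C(=O)Cl (its atoms remain only in intermediate 6)
Why: N-acylation through a mixed anhydride; the LiCl-activated oxazolidinone attacks the less hindered aryloxyacetyl carbonyl of 6, and no strong base touches the propenyl arene.

Step 4
Reactants: 8 ethyl (S)-lactate; 9 4-bromo-2,6-dimethoxyphenol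
Product: 10 ethyl (R)-2-(4-bromo-2,6-dimethoxyphenoxy)propanoate
Conditions: PPh3, DIAD, THF, 0 °C to rt
Reagents that add atoms: none
Why: Mitsunobu etherification; the phenoxide displaces the alkoxyphosphonium group in an SN2 step at the ester-activated carbon, so the (S) carbinol is inverted to the (R) aryl ether, which is C8 of the target.

Step 5
Reactants: 10 ethyl (R)-2-(4-bromo-2,6-dimethoxyphenoxy)propanoate
Product: 11 (R)-2-(4-bromo-2,6-dimethoxyphenoxy)-N-methoxy-N-methylpropanamide
Conditions: MeNH(OMe)·HCl, i-PrMgCl, THF, −20 °C to 0 °C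
Reagents that add atoms: N,O-dimethylhydroxylamine hydrochloride, CNOC.Cl
Why: Weinreb amide formation by aminolysis of the ester with the chloromagnesium amide made in the flask; at −20 °C acyl substitution outruns α-deprotonation, as with O-protected lactates, and the aryl bromide does not exchange with i-PrMgCl.

Step 6
Reactants: 11 (R)-2-(4-bromo-2,6-dimethoxyphenoxy)-N-methoxy-N-methylpropanamide; 12 5-bromo-1,2,3-trimethoxybenzene
Product: 14 (R)-2-(4-bromo-2,6-dimethoxyphenoxy)-1-(3,4,5-trimethoxyphenyl)propan-1-one, via 3,4,5-trimethoxyphenylmagnesium bromide 13 (not isolated)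
Conditions: 12, Mg, THF, 50 °C; then 11, THF, −10 °C to 0 °C; cold aq NH4Cl
Reagents that add atoms: magnesium, [Mg] (kept only in intermediate 13)
Why: Weinreb ketone synthesis; the magnesium chelate of the tetrahedral adduct stops the reaction after one addition and is not enolisable, so C8 keeps its configuration until the cold, mildly acidic quench releases the ketone.

Step 7
Reactants: 14 (R)-2-(4-bromo-2,6-dimethoxyphenoxy)-1-(3,4,5-trimethoxyphenyl)propan-1-one
Product: 15 (1S,2R)-2-(4-bromo-2,6-dimethoxyphenoxy)-1-(3,4,5-trimethoxyphenyl)propan-1-ol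
Conditions: Zn(BH4)2 (Et2O solution from ZnCl2 and NaBH4), Et2O, −20 °C to 0 °C
Reagents that add atoms: none
Why: Chelation-controlled (Cram-chelate) ketone reduction; zinc bridges the carbonyl oxygen and the C8 aryloxy oxygen, locking the C7–C8 rotamer, and hydride enters past the C8 hydrogen instead of the methyl group, which should give the erythro (7S,8R) alcohol.

Step 8
Reactants: 15 (1S,2R)-2-(4-bromo-2,6-dimethoxyphenoxy)-1-(3,4,5-trimethoxyphenyl)propan-1-ol
Product: 16 tert-butyl{[(1S,2R)-2-(4-bromo-2,6-dimethoxyphenoxy)-1-(3,4,5-trimethoxyphenyl)propyl]oxy}dimethylsilane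
Conditions: t-BuMe2SiOTf, 2,6-lutidine, CH2Cl2, 0 °C
Reagents that add atoms: tert-butyldimethylsilyl trifluoromethanesulfonate, CC(C)(C)[Si](C)(C)OS(=O)(=O)C(F)(F)F
Why: Silylation of a hindered secondary benzylic alcohol with the silyl triflate and a non-nucleophilic base; the ether formed withstands organolithium, amide base and hydride reagents.

Step 9
Reactants: 16 tert-butyl{[(1S,2R)-2-(4-bromo-2,6-dimethoxyphenoxy)-1-(3,4,5-trimethoxyphenyl)propyl]oxy}dimethylsilane
Product: 19 (4-{[(1S,2R)-1-[(tert-butyldimethylsilyl)oxy]-1-(3,4,5-trimethoxyphenyl)propan-2-yl]oxy}-3,5-dimethoxyphenyl)methanol, via aryllithium 17 (not isolated), via aldehyde 18 (not isolated)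
Conditions: n-BuLi, THF, −78 °C; DMF, −78 °C to 0 °C; then MeOH, NaBH4, 0 °C
Reagents that add atoms: N,N-dimethylformamide, CN(C)C=O; n-butyllithium, [Li]CCCC (lithium kept only in intermediate 17)
Why: Bromine–lithium exchange is far faster at −78 °C than ortho-lithiation or attack at silicon; the aryllithium is formylated by DMF (Bouveault aldehyde synthesis), and the aldehyde released on adding methanol is reduced at once by borohydride.

Step 10
Reactants: 19 (4-{[(1S,2R)-1-[(tert-butyldimethylsilyl)oxy]-1-(3,4,5-trimethoxyphenyl)propan-2-yl]oxy}-3,5-dimethoxyphenyl)methanol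
Product: 20 tert-butyl{[(1S,2R)-2-[4-(bromomethyl)-2,6-dimethoxyphenoxy]-1-(3,4,5-trimethoxyphenyl)propyl]oxy}dimethylsilane
Conditions: CBr4, PPh3, CH2Cl2, 0 °C; used without storage
Reagents that add atoms: carbon tetrabromide, BrC(Br)(Br)Br
Why: Appel bromination of the primary benzylic alcohol under neutral conditions, which spares the acid-sensitive benzylic silyl ether; the electron-rich bromide is filtered through a short pad and used directly.

Step 11
Reactants: 7 (R)-4-benzyl-3-(2-{2,6-dimethoxy-4-[(E)-prop-1-enyl]phenoxy}acetyl)-1,3-oxazolidin-2-one; 20 tert-butyl{[(1S,2R)-2-[4-(bromomethyl)-2,6-dimethoxyphenoxy]-1-(3,4,5-trimethoxyphenyl)propyl]oxy}dimethylsilane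
Product: 22 (R)-4-benzyl-3-[(S)-3-(4-{[(1S,2R)-1-[(tert-butyldimethylsilyl)oxy]-1-(3,4,5-trimethoxyphenyl)propan-2-yl]oxy}-3,5-dimethoxyphenyl)-2-{2,6-dimethoxy-4-[(E)-prop-1-enyl]phenoxy}propanoyl]-1,3-oxazolidin-2-one, via sodium Z-enolate 21 (not isolated)
Conditions: 7 (1.5 equiv), NaN(SiMe3)2 (1.4 equiv), THF, −78 °C; then 20 (1.0 equiv), −78 °C to −45 °C; AcOH quench at −45 °C
Reagents that add atoms: sodium bis(trimethylsilyl)amide, C[Si](C)(C)N([Na])[Si](C)(C)C (sodium kept only in intermediate 21)
Why: The amide base deprotonates 7 at −78 °C to the Z enolate 21, in which sodium is held between the enolate oxygen and the oxazolidinone carbonyl oxygen, so the imide is planar and rigid. In this chelate the (R)-benzyl group covers one face of the α-carbon, and the benzylic bromide 20 attacks the open face in an SN2 step with loss of bromide, forming the C7'–C8' bond. That face gives the (S) α-carbon, which becomes (R)-C8' once the acyl carbon is reduced to the C9' methyl; the centre is controlled by the auxiliary alone and is independent of the remote C7 and C8 centres of 20. The closest known reaction type is the alkylation of sodium enolates of N-(alkoxyacetyl)- and N-(aryloxyacetyl)oxazolidinones with allylic and benzylic halides, the glycolate variant of the Evans alkylation. No ring is closed. The step needs C- over O-alkylation (favoured by the soft benzylic bromide and the chelated enolate), mono- over dialkylation (the product α-carbon is tertiary and hindered) and alkylation over enolate breakdown (secured by keeping the cold enolate in excess and 20, activated by its para alkoxy group, as the limiting partner). The propenyl group, the silyl ether and the aryl ethers are inert to the base at this temperature.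

Step 12
Reactants: 22 (R)-4-benzyl-3-[(S)-3-(4-{[(1S,2R)-1-[(tert-butyldimethylsilyl)oxy]-1-(3,4,5-trimethoxyphenyl)propan-2-yl]oxy}-3,5-dimethoxyphenyl)-2-{2,6-dimethoxy-4-[(E)-prop-1-enyl]phenoxy}propanoyl]-1,3-oxazolidin-2-one
Product: 23 (S)-3-(4-{[(1S,2R)-1-[(tert-butyldimethylsilyl)oxy]-1-(3,4,5-trimethoxyphenyl)propan-2-yl]oxy}-3,5-dimethoxyphenyl)-2-{2,6-dimethoxy-4-[(E)-prop-1-enyl]phenoxy}propan-1-ol
Conditions: LiBH4, MeOH (1.1 equiv), THF, 0 °C to rt
Reagents that add atoms: none
Why: Reductive cleavage of the N-acyloxazolidinone; hydride attacks the exocyclic, lithium-activated carbonyl, and the aldehyde released is reduced further to the primary alcohol while 5 is set free for reuse; the medium is not basic enough to epimerise C8'.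

Step 13
Reactants: 23 (S)-3-(4-{[(1S,2R)-1-[(tert-butyldimethylsilyl)oxy]-1-(3,4,5-trimethoxyphenyl)propan-2-yl]oxy}-3,5-dimethoxyphenyl)-2-{2,6-dimethoxy-4-[(E)-prop-1-enyl]phenoxy}propan-1-ol
Product: 24 (S)-3-(4-{[(1S,2R)-1-[(tert-butyldimethylsilyl)oxy]-1-(3,4,5-trimethoxyphenyl)propan-2-yl]oxy}-3,5-dimethoxyphenyl)-2-{2,6-dimethoxy-4-[(E)-prop-1-enyl]phenoxy}propyl 4-methylbenzenesulfonate
Conditions: TsCl, Et3N, DMAP (cat.), CH2Cl2, 0 °C to rt
Reagents that add atoms: 4-methylbenzenesulfonyl chloride, Cc1ccc(cc1)S(Cl)(=O)=O
Why: Sulfonylation of the only free hydroxyl group, a primary alcohol, under standard amine-base conditions.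

Step 14
Reactants: 24 (S)-3-(4-{[(1S,2R)-1-[(tert-butyldimethylsilyl)oxy]-1-(3,4,5-trimethoxyphenyl)propan-2-yl]oxy}-3,5-dimethoxyphenyl)-2-{2,6-dimethoxy-4-[(E)-prop-1-enyl]phenoxy}propyl 4-methylbenzenesulfonate
Product: 25 tert-butyl{[(1S,2R)-2-(4-{(2R)-2-[2,6-dimethoxy-4-((E)-prop-1-enyl)phenoxy]propyl}-2,6-dimethoxyphenoxy)-1-(3,4,5-trimethoxyphenyl)propyl]oxy}dimethylsilane
Conditions: LiBHEt3, THF, 0 °C to rt
Reagents that add atoms: none
Why: SN2 displacement of a primary tosylate by the strongly nucleophilic triethylborohydride turns C9' into a methyl group; C8' is not a reacting centre, and its descriptor changes from S to R only because the substituent priorities change.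

Step 15
Reactants: 25 tert-butyl{[(1S,2R)-2-(4-{(2R)-2-[2,6-dimethoxy-4-((E)-prop-1-enyl)phenoxy]propyl}-2,6-dimethoxyphenoxy)-1-(3,4,5-trimethoxyphenyl)propyl]oxy}dimethylsilane
Product: 26 (1S,2R)-2-(4-{(2R)-2-[2,6-dimethoxy-4-((E)-prop-1-enyl)phenoxy]propyl}-2,6-dimethoxyphenoxy)-1-(3,4,5-trimethoxyphenyl)propan-1-ol
Conditions: Bu4NF, THF, 0 °C to rt
Reagents that add atoms: none
Why: Fluoride-induced desilylation driven by the strong Si–F bond; the conditions are neutral to mildly basic, so neither the benzylic C7–O bond nor the propenyl group is at risk.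

Step 16
Reactants: 26 (1S,2R)-2-(4-{(2R)-2-[2,6-dimethoxy-4-((E)-prop-1-enyl)phenoxy]propyl}-2,6-dimethoxyphenoxy)-1-(3,4,5-trimethoxyphenyl)propan-1-ol
Product: 27 (1S,2R)-2-(4-{(2R)-2-[2,6-dimethoxy-4-((E)-prop-1-enyl)phenoxy]propyl}-2,6-dimethoxyphenoxy)-1-(3,4,5-trimethoxyphenyl)propyl acetate
Conditions: Ac2O, pyridine, DMAP (cat.), CH2Cl2, rt
Reagents that add atoms: acetic anhydride, CC(=O)OC(C)=O
Why: DMAP-catalysed O-acylation of the secondary benzylic alcohol with retention at C7, since only the O–H bond is broken; this gives the (7S,8R,8'R) target.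

## Compound list

1 | 4-allyl-2,6-dimethoxyphenol | C=CCc1cc(OC)c(O)c(OC)c1 | starting material
2 | 2,6-dimethoxy-4-[(E)-prop-1-enyl]phenol | C/C=C/c1cc(OC)c(O)c(OC)c1 | intermediate
3 | bromoacetic acid | OC(=O)CBr | starting material
4 | 2-{2,6-dimethoxy-4-[(E)-prop-1-enyl]phenoxy}acetic acid | C/C=C/c1cc(OC)c(OCC(O)=O)c(OC)c1 | intermediate
5 | (R)-4-benzyl-1,3-oxazolidin-2-one | O=C1N[C@H](Cc2ccccc2)CO1 | starting material
6 | 2-{2,6-dimethoxy-4-[(E)-prop-1-enyl]phenoxy}acetic pivalic anhydride (not isolated) | C/C=C/c1cc(OC)c(OCC(=O)OC(=O)C(C)(C)C)c(OC)c1 | intermediate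
7 | (R)-4-benzyl-3-(2-{2,6-dimethoxy-4-[(E)-prop-1-enyl]phenoxy}acetyl)-1,3-oxazolidin-2-one | C/C=C/c1cc(OC)c(OCC(=O)N2[C@H](Cc3ccccc3)COC2=O)c(OC)c1 | intermediate
8 | ethyl (S)-lactate | C[C@H](O)C(=O)OCC | starting material
9 | 4-bromo-2,6-dimethoxyphenol | COc1cc(Br)cc(OC)c1O | starting material
10 | ethyl (R)-2-(4-bromo-2,6-dimethoxyphenoxy)propanoate | C[C@@H](Oc1c(OC)cc(Br)cc1OC)C(=O)OCC | intermediate
11 | (R)-2-(4-bromo-2,6-dimethoxyphenoxy)-N-methoxy-N-methylpropanamide | C[C@@H](Oc1c(OC)cc(Br)cc1OC)C(=O)N(C)OC | intermediate
12 | 5-bromo-1,2,3-trimethoxybenzene | COc1cc(Br)cc(OC)c1OC | starting material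
13 | 3,4,5-trimethoxyphenylmagnesium bromide (not isolated) | COc1cc([Mg]Br)cc(OC)c1OC | intermediate
14 | (R)-2-(4-bromo-2,6-dimethoxyphenoxy)-1-(3,4,5-trimethoxyphenyl)propan-1-one | C[C@@H](Oc1c(OC)cc(Br)cc1OC)C(=O)c1cc(OC)c(OC)c(OC)c1 | intermediate
15 | (1S,2R)-2-(4-bromo-2,6-dimethoxyphenoxy)-1-(3,4,5-trimethoxyphenyl)propan-1-ol | C[C@@H](Oc1c(OC)cc(Br)cc1OC)[C@@H](O)c1cc(OC)c(OC)c(OC)c1 | intermediate
16 | tert-butyl{[(1S,2R)-2-(4-bromo-2,6-dimethoxyphenoxy)-1-(3,4,5-trimethoxyphenyl)propyl]oxy}dimethylsilane | C[C@@H](Oc1c(OC)cc(Br)cc1OC)[C@@H](O[Si](C)(C)C(C)(C)C)c1cc(OC)c(OC)c(OC)c1 | intermediate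
17 | aryllithium from 16, lithium in place of bromine on ring B (not isolated) | C[C@@H](Oc1c(OC)cc([Li])cc1OC)[C@@H](O[Si](C)(C)C(C)(C)C)c1cc(OC)c(OC)c(OC)c1 | intermediate
18 | 4-{[(1S,2R)-1-[(tert-butyldimethylsilyl)oxy]-1-(3,4,5-trimethoxyphenyl)propan-2-yl]oxy}-3,5-dimethoxybenzaldehyde (not isolated) | C[C@@H](Oc1c(OC)cc(C=O)cc1OC)[C@@H](O[Si](C)(C)C(C)(C)C)c1cc(OC)c(OC)c(OC)c1 | intermediate
19 | (4-{[(1S,2R)-1-[(tert-butyldimethylsilyl)oxy]-1-(3,4,5-trimethoxyphenyl)propan-2-yl]oxy}-3,5-dimethoxyphenyl)methanol | C[C@@H](Oc1c(OC)cc(CO)cc1OC)[C@@H](O[Si](C)(C)C(C)(C)C)c1cc(OC)c(OC)c(OC)c1 | intermediate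
20 | tert-butyl{[(1S,2R)-2-[4-(bromomethyl)-2,6-dimethoxyphenoxy]-1-(3,4,5-trimethoxyphenyl)propyl]oxy}dimethylsilane | BrCc1cc(OC)c(O[C@H](C)[C@@H](O[Si](C)(C)C(C)(C)C)c2cc(OC)c(OC)c(OC)c2)c(OC)c1 | intermediate
21 | sodium Z-enolate of 7 (not isolated) | C/C=C/c1cc(OC)c(O/C=C(\[O-])N2[C@H](Cc3ccccc3)COC2=O)c(OC)c1.[Na+] | intermediate
22 | (R)-4-benzyl-3-[(S)-3-(4-{[(1S,2R)-1-[(tert-butyldimethylsilyl)oxy]-1-(3,4,5-trimethoxyphenyl)propan-2-yl]oxy}-3,5-dimethoxyphenyl)-2-{2,6-dimethoxy-4-[(E)-prop-1-enyl]phenoxy}propanoyl]-1,3-oxazolidin-2-one | C/C=C/c1cc(OC)c(O[C@@H](Cc2cc(OC)c(O[C@H](C)[C@@H](O[Si](C)(C)C(C)(C)C)c3cc(OC)c(OC)c(OC)c3)c(OC)c2)C(=O)N2[C@H](Cc3ccccc3)COC2=O)c(OC)c1 | intermediate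
23 | (S)-3-(4-{[(1S,2R)-1-[(tert-butyldimethylsilyl)oxy]-1-(3,4,5-trimethoxyphenyl)propan-2-yl]oxy}-3,5-dimethoxyphenyl)-2-{2,6-dimethoxy-4-[(E)-prop-1-enyl]phenoxy}propan-1-ol | C/C=C/c1cc(OC)c(O[C@@H](Cc2cc(OC)c(O[C@H](C)[C@@H](O[Si](C)(C)C(C)(C)C)c3cc(OC)c(OC)c(OC)c3)c(OC)c2)CO)c(OC)c1 | intermediate
24 | 4-methylbenzenesulfonate of 23, (S) at C8' | C/C=C/c1cc(OC)c(O[C@@H](Cc2cc(OC)c(O[C@H](C)[C@@H](O[Si](C)(C)C(C)(C)C)c3cc(OC)c(OC)c(OC)c3)c(OC)c2)COS(=O)(=O)c2ccc(C)cc2)c(OC)c1 | intermediate
25 | tert-butyl{[(1S,2R)-2-(4-{(2R)-2-[2,6-dimethoxy-4-((E)-prop-1-enyl)phenoxy]propyl}-2,6-dimethoxyphenoxy)-1-(3,4,5-trimethoxyphenyl)propyl]oxy}dimethylsilane | C/C=C/c1cc(OC)c(O[C@H](C)Cc2cc(OC)c(O[C@H](C)[C@@H](O[Si](C)(C)C(C)(C)C)c3cc(OC)c(OC)c(OC)c3)c(OC)c2)c(OC)c1 | intermediate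
26 | (1S,2R)-2-(4-{(2R)-2-[2,6-dimethoxy-4-((E)-prop-1-enyl)phenoxy]propyl}-2,6-dimethoxyphenoxy)-1-(3,4,5-trimethoxyphenyl)propan-1-ol | C/C=C/c1cc(OC)c(O[C@H](C)Cc2cc(OC)c(O[C@H](C)[C@@H](O)c3cc(OC)c(OC)c(OC)c3)c(OC)c2)c(OC)c1 | intermediate
27 | (1S,2R)-2-(4-{(2R)-2-[2,6-dimethoxy-4-((E)-prop-1-enyl)phenoxy]propyl}-2,6-dimethoxyphenoxy)-1-(3,4,5-trimethoxyphenyl)propyl acetate, (7S,8R,8'R) | C/C=C/c1cc(OC)c(O[C@H](C)Cc2cc(OC)c(O[C@H](C)[C@@H](OC(C)=O)c3cc(OC)c(OC)c(OC)c3)c(OC)c2)c(OC)c1 | target

## Step count and risks

Total: 16 steps. Longest linear sequence: 13 steps (steps 4 to 16, from 8 and 9). The ring C branch (steps 1 to 3) joins at step 11.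

Least certain steps:

**Step 11 (key step).**
- Risk: the sodium enolate 21 may fragment (loss of the oxazolidinone through a ketene) faster than a large benzylic bromide is alkylated between −78 °C and −45 °C. This would leave 20 unconsumed. A smaller risk is loss of facial selectivity if part of the reaction runs through a non-chelated enolate.
- Fallback: it sets out from 16. Bromine–lithium exchange to 17 and opening of (S)-2-methyloxirane at its CH2 terminus, assisted by BF3·OEt2 at −78 °C, should give the secondary alcohol (S)-1-(4-{[(1S,2R)-1-[(tert-butyldimethylsilyl)oxy]-1-(3,4,5-trimethoxyphenyl)propan-2-yl]oxy}-3,5-dimethoxyphenyl)propan-2-ol F1 with the epoxide stereocentre untouched. Mitsunobu etherification of F1 with phenol 2 (PPh3, DIAD) then inverts this centre and comes back to the route at 25.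
- Trade-off: this path is shorter than steps 9 to 14. However, it rests on substitution by a hindered phenol at an unactivated secondary carbon, with elimination to a conjugated alkene as a competitor, which is exactly what the main route avoids.

**Step 7.**
- Risk: chelation may be incomplete, because an aryloxy oxygen is a weak donor for zinc. Part of the reduction would then follow the Felkin–Anh course, and facial selectivity at C7 would be poor.
- Fallback: it sets out from 14. The (1R,2R) alcohol F2, formed alongside 15 (or made on purpose with a bulky non-chelating hydride such as LiBH(s-Bu)3), is separated. It is inverted at C7 by a Mitsunobu reaction with 4-nitrobenzoic acid to give the (1S,2R) 4-nitrobenzoate ester F3. Methanolysis with K2CO3 in MeOH then comes back to the route at 15.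

**Step 4.**
- Risk: the di-ortho-substituted phenoxide may displace the alkoxyphosphonium group slowly, so that alkylation of the reduced azodicarboxylate or elimination to the acrylate competes.
- Fallback: it sets out from 8. Tosylation (TsCl, Et3N, DMAP) gives the lactate tosylate ethyl (S)-2-[(4-methylbenzenesulfonyl)oxy]propanoate F4, and the potassium salt of 9 (K2CO3, MeCN, 60 °C) displaces the sulfonate in a classical SN2 step with the same inversion, coming back at 10.

**Step 14.**
- Risk: the tosylate carbon is β-branched and β-oxygenated, so hydride attack at sulfur (returning 23) or E2 elimination to an enol ether may compete with substitution at carbon.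
- Fallback: it sets out from 23. Iodination with I2, PPh3 and imidazole gives the primary iodide F5, which is reduced by NaBH4 in DMSO at 60 °C, a softer leaving group paired with a less basic hydride, and comes back at 25.

**Step 1.**
- Risk: geometric control may be incomplete, with some Z isomer carried forward, or the free phenol may inhibit the catalyst.
- Fallback: it sets out from 9 and reaches 2 directly by Suzuki–Miyaura coupling with potassium (E)-prop-1-enyltrifluoroborate (Pd(OAc)2, SPhos, K3PO4, toluene–H2O, 80 °C). The alkene geometry is carried over from the boron reagent, and no new intermediate is made.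

## Further compounds

F1 | step 11 | (S)-1-(4-{[(1S,2R)-1-[(tert-butyldimethylsilyl)oxy]-1-(3,4,5-trimethoxyphenyl)propan-2-yl]oxy}-3,5-dimethoxyphenyl)propan-2-ol | C[C@H](O)Cc1cc(OC)c(O[C@H](C)[C@@H](O[Si](C)(C)C(C)(C)C)c2cc(OC)c(OC)c(OC)c2)c(OC)c1
F2 | step 7 | (1R,2R)-2-(4-bromo-2,6-dimethoxyphenoxy)-1-(3,4,5-trimethoxyphenyl)propan-1-ol | C[C@@H](Oc1c(OC)cc(Br)cc1OC)[C@H](O)c1cc(OC)c(OC)c(OC)c1
F3 | step 7 | (1S,2R)-2-(4-bromo-2,6-dimethoxyphenoxy)-1-(3,4,5-trimethoxyphenyl)propyl 4-nitrobenzoate | C[C@@H](Oc1c(OC)cc(Br)cc1OC)[C@@H](OC(=O)c1ccc(cc1)[N+](=O)[O-])c1cc(OC)c(OC)c(OC)c1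
F4 | step 4 | ethyl (S)-2-[(4-methylbenzenesulfonyl)oxy]propanoate | CCOC(=O)[C@H](C)OS(=O)(=O)c1ccc(C)cc1
F5 | step 14 | tert-butyl{[(1S,2R)-2-(4-{(2S)-2-[2,6-dimethoxy-4-((E)-prop-1-enyl)phenoxy]-3-iodopropyl}-2,6-dimethoxyphenoxy)-1-(3,4,5-trimethoxyphenyl)propyl]oxy}dimethylsilane | C/C=C/c1cc(OC)c(O[C@@H](Cc2cc(OC)c(O[C@H](C)[C@@H](O[Si](C)(C)C(C)(C)C)c3cc(OC)c(OC)c(OC)c3)c(OC)c2)CI)c(OC)c1
F0 | step 1 | none | none
A1 | alternative 1 | 3,4,5-trimethoxybenzaldehyde | COc1cc(C=O)cc(OC)c1OC
A2 | alternative 1 | acetaldehyde | CC=O
A3 | alternative 1 | (S)-2-hydroxy-1-(3,4,5-trimethoxyphenyl)propan-1-one | C[C@H](O)C(=O)c1cc(OC)c(OC)c(OC)c1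
A4 | alternative 2 | 4-bromo-2,6-dimethoxyphenyl acetate | CC(=O)Oc1c(OC)cc(Br)cc1OC
A5 | alternative 2 | {4-[(Z)-2-(4-bromo-2,6-dimethoxyphenoxy)prop-1-enyl]-2,6-dimethoxyphenoxy}tri(propan-2-yl)silane | CC(C)[Si](Oc1c(OC)cc(/C=C(/C)Oc2c(OC)cc(Br)cc2OC)cc1OC)(C(C)C)C(C)C
A6 | alternative 2 | {4-[(2R)-2-(4-bromo-2,6-dimethoxyphenoxy)propyl]-2,6-dimethoxyphenoxy}tri(propan-2-yl)silane | CC(C)[Si](Oc1c(OC)cc(C[C@@H](C)Oc2c(OC)cc(Br)cc2OC)cc1OC)(C(C)C)C(C)C
A7 | alternative 3 | (1S,2R)-1-(allyloxy)-1-(3,4,5-trimethoxyphenyl)propan-2-ol | C[C@@H](O)[C@@H](OCC=C)c1cc(OC)c(OC)c(OC)c1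
A8 | alternative 3 | 4-fluoro-3,5-dimethoxybenzaldehyde | COc1cc(C=O)cc(OC)c1F
A9 | alternative 3 | 4-{[(1S,2R)-1-(allyloxy)-1-(3,4,5-trimethoxyphenyl)propan-2-yl]oxy}-3,5-dimethoxybenzaldehyde | C[C@@H](Oc1c(OC)cc(C=O)cc1OC)[C@@H](OCC=C)c1cc(OC)c(OC)c(OC)c1
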